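**Retrosynthetic overview**
1. The ring oxirane comes last: peracid epoxidation of the E-configured C1=C10 alkene of a (4Z)-germacradienolide ester, from the outer face.
2. Key C–O disconnection at the C8 ester: photoredox-triggered, stereoinvertive displacement of an 8α-O–TEMPO ether by (2S,3S)-epoxyangelic acid (acid from angelic acid by reduction, Sharpless epoxidation, RuO4 oxidation).
3. The ten-membered carbocycle and the γ-lactone close together: CrCl2-mediated intramolecular allylation/lactonisation of a (bromomethyl)enoate–enal, in which the C8 stereocentre directs C6 and C7.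
4. The C8–O stereocentre comes from an enamine-catalysed α-oxyamination of a C12 hydroxy aldehyde; C11–C13 come from methyl propiolate.
5. The hydroxy aldehyde comes from (2Z,6E)-farnesol, made from geranyl bromide and 3-methylbut-2-enoic acid by Z-selective γ-alkylation. Ring order: carbocycle plus lactone in one step, then the ring oxirane; the ester oxirane is made separately.

Assumption: the target SMILES is read as the 4Z alkene with a trans 1,10-oxirane; germacrane numbering is used for positions (C6 lactone carbinol, C7 ring-fusion carbon, C8 ester carbon, C11–C13 the methylene-lactone carbons); TEMPO = 2,2,6,6-tetramethylpiperidin-1-oxyl and TMP–O is its O-bound residue.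

**Step 1**
Reactants: 1 geranyl bromide; 2 3-methylbut-2-enoic acid
Product: 4 (2Z,6E)-3,7,11-trimethyldodeca-2,6,10-trienoic acid, via dicopper dienolate 3 (not isolated)
Conditions: 2, LiN(iPr)2 (2.2 equiv), THF, −78 to 0 °C; CuI (2 equiv), −78 °C; then 1, −78 to −20 °C; H3O+
Reagents that add atoms: none
Why: Known γ-selective allylation of the dicopper dienolate (monovalent copper) of 3-methylbut-2-enoic acid; deprotonation and C–C bond formation occur at the methyl cis to the carboxylate by SN2 attack on the allylic bromide, so the new chain is cis to CO2H (2Z) and the E alkene of 1 is carried over unchanged; no stereocentre is formed.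

**Step 2**
Reactants: 4 (2Z,6E)-3,7,11-trimethyldodeca-2,6,10-trienoic acid
Product: 5 (2Z,6E)-3,7,11-trimethyldodeca-2,6,10-trien-1-ol [(2Z,6E)-farnesol]
Conditions: LiAlH4, Et2O, 0 °C
Reagents that add atoms: none
Why: Hydride 1,2-reduction of the conjugated acid to the allylic alcohol (as geranic acid to geraniol); alkene geometries are retained and no stereocentre is formed.

**Step 3**
Reactants: 5 (2Z,6E)-farnesol
Product: 7 (2Z,6E)-10,11-epoxy-3,7,11-trimethyldodeca-2,6-dien-1-ol (racemic), via terminal bromohydrin 6 (not isolated)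
Conditions: NBS, THF/H2O, 0 °C; then K2CO3, MeOH, rt
Reagents that add atoms: water, O (epoxide oxygen); N-bromosuccinimide, O=C1CCC(=O)N1Br (bromine of 6 only)
Why: van Tamelen terminal-selective bromohydrin formation (water opens the bromonium ion at the tertiary carbon; the 2,3-alkene is deactivated by the allylic hydroxyl) followed by Williamson-type ring closure; the epoxide is racemic, which does not matter because its stereocentre is cleaved away in step 4.

**Step 4**
Reactants: 7 (2Z,6E)-10,11-epoxyfarnesol
Product: 9 (4E,8Z)-10-hydroxy-4,8-dimethyldeca-4,8-dienal, via 10,11-glycol 8 (not isolated)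
Conditions: H5IO6, THF/Et2O, 0 °C
Reagents that add atoms: water, O (in glycol 8 only; it leaves with acetone)
Why: Acid-assisted opening of the epoxide to the glycol and Malaprade periodate cleavage release acetone and the C12 aldehyde; no stereocentre remains.

**Step 5**
Reactants: 9 (4E,8Z)-10-hydroxy-4,8-dimethyldeca-4,8-dienal
Product: 10 (2S,4E,8Z)-10-hydroxy-4,8-dimethyl-2-[(2,2,6,6-tetramethylpiperidin-1-yl)oxy]deca-4,8-dienal
Conditions: TEMPO (2.2 equiv), CuCl2 (10 mol%), (2S,5S)-5-benzyl-2-tert-butyl-3-methylimidazolidin-4-one·TFA (20 mol%), acetone, −10 °C, argon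
Reagents that add atoms: TEMPO, CC1(C)CCCC(C)(C)N1[O]
Why: Known enamine α-oxyamination of aldehydes (C–O bond formation); the E-enamine points away from the tert-butyl group, the benzyl group blocks the Re face and the copper-bound nitroxide adds to the Si face, giving the 2S aldehyde (future C8, 8α-oxygen), while the TFA salt and the oxygen-free medium keep the copper/TEMPO pair from oxidising the free allylic alcohol.

**Step 6**
Reactants: 10 (2S)-α-aminoxy aldehyde; 11 methyl propiolate
Product: 13 methyl (4S,6E,10Z)-3,12-dihydroxy-6,10-dimethyl-2-methylidene-4-[(2,2,6,6-tetramethylpiperidin-1-yl)oxy]dodeca-6,10-dienoate (both C3 epimers), via α-aluminoacrylate 12 (not isolated)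
Conditions: 11, iBu2AlH, N-methylmorpholine N-oxide, THF, 0 °C; then 10, −10 °C to rt; aq KNaC4H4O6
Reagents that add atoms: none
Why: Hydroalumination of the propiolate gives the α-aluminoacrylate, which adds 1,2 to the aldehyde (vinylalane version of the Morita–Baylis–Hillman reaction) without basic conditions that could epimerise C8; the new C7 carbinol forms as an epimer mixture that is erased in step 8, and excess reagent (3.2 equiv) covers the equivalent consumed by the free hydroxyl.

**Step 7**
Reactants: 13 Morita–Baylis–Hillman diol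
Product: 14 methyl (4S,6E,10Z)-3-hydroxy-6,10-dimethyl-2-methylidene-12-oxo-4-[(2,2,6,6-tetramethylpiperidin-1-yl)oxy]dodeca-6,10-dienoate (both C3 epimers)
Conditions: PhI(OAc)2, TEMPO (10 mol%), CH2Cl2, rt
Reagents that add atoms: none
Why: Oxoammonium-mediated oxidation is selective for the primary allylic alcohol over the hindered secondary one and is known to turn nerol into neral without Z-to-E isomerisation; the alkoxyamine and both alkenes are inert.

**Step 8**
Reactants: 14 hydroxy enal
Product: 15 methyl (2Z,4S,6E,10Z)-2-(bromomethyl)-6,10-dimethyl-12-oxo-4-[(2,2,6,6-tetramethylpiperidin-1-yl)oxy]dodeca-2,6,10-trienoate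
Conditions: NBS, Me2S, CH2Cl2, −30 to 0 °C
Reagents that add atoms: N-bromosuccinimide, O=C1CCC(=O)N1Br
Why: Corey–Kim-type activation of the Morita–Baylis–Hillman alcohol as an alkoxysulfonium salt and SN2′ attack of bromide give the thermodynamically preferred (Z)-2-(bromomethyl)enoate; the C7 stereocentre disappears and C8 is untouched.

**Step 9**
Reactants: 15 bromomethyl enoate enal
Product: 18 (3aS,4S,6E,10Z,11aR)-6,10-dimethyl-3-methylidene-4-[(2,2,6,6-tetramethylpiperidin-1-yl)oxy]-3a,4,5,8,9,11a-hexahydrocyclodeca[b]furan-2(3H)-one, via allylchromium dichloride 16 (not isolated), via chromium alkoxide 17 (not isolated)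
Conditions: CrCl2 (6 equiv), THF, rt, syringe-pump addition of 15 (final 2 mM); aq NH4Cl
Reagents that add atoms: none
Why: Intramolecular Nozaki–Hiyama–Kishi allylation (divalent chromium inserts into C–Br; the trivalent allylchromium adds γ-selectively through a six-membered chair) followed by lactonisation of the chromium alkoxide in the flask; the E-type allylchromium gives the 6,7-anti adduct (trans-fused lactone), and C8 reacts with H8 eclipsing the alkene (A1,3 strain), the bulky TMP–O group anti to the incoming aldehyde and the ring tether gauche, which sets 11aR and 3aS (the target's C6/C7 configuration with the C8 oxygen trans to C11, i.e. 8α).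

**Step 10**
Reactants: 19 angelic acid
Product: 20 (2Z)-2-methylbut-2-en-1-ol
Conditions: LiAlH4, Et2O, 0 °C
Reagents that add atoms: none
Why: Hydride reduction of the acid to the allylic alcohol with retention of the Z geometry; no stereocentre is formed.

**Step 11**
Reactants: 20 (2Z)-2-methylbut-2-en-1-ol
Product: 21 [(2R,3S)-2,3-dimethyloxiran-2-yl]methanol
Conditions: Ti(OiPr)4 (10 mol%), D-(−)-diethyl tartrate (12 mol%), tBuOOH, 4 Å molecular sieves, CH2Cl2, −20 °C
Reagents that add atoms: tert-butyl hydroperoxide, CC(C)(C)OO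
Why: Sharpless asymmetric epoxidation; with the D-tartrate the titanium-bound peroxide adds to the face opposite to the one used by the L-tartrate (which gives (2S,3S)-epoxygeraniol), giving the (2R,3S) epoxy alcohol, and syn addition keeps CH2OH and the C3 methyl cis.

**Step 12**
Reactants: 21 [(2R,3S)-2,3-dimethyloxiran-2-yl]methanol
Product: 22 (2S,3S)-2,3-dimethyloxirane-2-carboxylic acid
Conditions: RuCl3 (2 mol%), NaIO4 (4 equiv), MeCN/EtOAc/H2O, 0 °C to rt
Reagents that add atoms: water, O (carboxyl oxygen, via the aldehyde hydrate)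
Why: RuO4 generated in the flask oxidises the primary alcohol to the acid without touching the epoxide; the stereocentres are unchanged and the C2 descriptor becomes S only because the CIP priorities change.

**Step 13**
Reactants: 18 8α-TMP–O macrolactone; 22 (2S,3S)-2,3-dimethyloxirane-2-carboxylic acid
Product: 23 (3aR,4R,6E,10Z,11aR)-6,10-dimethyl-3-methylidene-2-oxo-2,3,3a,4,5,8,9,11a-octahydrocyclodeca[b]furan-4-yl (2S,3S)-2,3-dimethyloxirane-2-carboxylate
Conditions: 22 (3 equiv), [Ir(dF(CF3)ppy)2(bpy)]PF6 (2 mol%), CH2Cl2/MeCN 1:1, 450 nm LEDs, 20 °C, argon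
Reagents that add atoms: none
Why: Proposed new method: the excited trivalent iridium photocatalyst oxidises the alkoxyamine nitrogen (estimated near +1.1 V vs SCE, below the trisubstituted alkenes and the undissociated acid), and in the radical cation the weakened C8–O bond is attacked from the rear by the carboxylic acid (nucleophile-assisted mesolysis, SN2) with loss of TEMPO, which the reduced photocatalyst and the released proton convert into TEMPO–H so the cycle is redox-neutral; an unstabilised secondary cation cannot form, so backside attack inverts C8 (8α-O to the 8β ester, 4R); the closest known reactions are the photocatalytic mesolytic cleavage of benzylic TEMPO ethers to carbocations trapped by O-nucleophiles and the anodic activation of TEMPO–Me as an SN2 methylating agent for carboxylic acids.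

**Step 14**
Reactants: 23 diene ester
Product: 24 target, (1R,6R,7R,8R,10R,4Z)-1,10-epoxy-8-{[(2S,3S)-2,3-dimethyloxiran-2-yl]carbonyloxy}germacra-4,11(13)-dien-12,6-olide
Conditions: mCPBA (1.05 equiv), NaHCO3, CH2Cl2, 0 °C
Reagents that add atoms: 3-chloroperoxybenzoic acid, OOC(=O)c1cccc(Cl)c1
Why: Prilezhaev epoxidation; the E-trisubstituted C1=C10 alkene is the most electron-rich (C4=C5 is deactivated by the allylic lactone oxygen, the methylene lactone is electron-poor) and the peracid attacks its exposed outer face to give the trans (1R,10R) oxirane, while NaHCO3 prevents acid-induced transannular cyclisation.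

**Compound list**
1 | geranyl bromide, (2E)-1-bromo-3,7-dimethylocta-2,6-diene | CC(C)=CCC/C(C)=C/CBr | starting material
2 | 3-methylbut-2-enoic acid | CC(C)=CC(O)=O | starting material
3 | dicopper dienolate of 2 (monovalent copper) | C=C(C)C=C(O[Cu])O[Cu] | intermediate (not isolated)
4 | (2Z,6E)-3,7,11-trimethyldodeca-2,6,10-trienoic acid | CC(C)=CCC/C(C)=C/CC/C(C)=C\C(O)=O | intermediate
5 | (2Z,6E)-3,7,11-trimethyldodeca-2,6,10-trien-1-ol | CC(C)=CCC/C(C)=C/CC/C(C)=C\CO | intermediate
6 | (2Z,6E)-10-bromo-3,7,11-trimethyldodeca-2,6-diene-1,11-diol (racemic) | CC(C)(O)C(Br)CC/C(C)=C/CC/C(C)=C\CO | intermediate (not isolated)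
7 | (2Z,6E)-10,11-epoxy-3,7,11-trimethyldodeca-2,6-dien-1-ol (racemic) | CC1(C)OC1CC/C(C)=C/CC/C(C)=C\CO | intermediate
8 | (2Z,6E)-3,7,11-trimethyldodeca-2,6-diene-1,10,11-triol (racemic) | CC(C)(O)C(O)CC/C(C)=C/CC/C(C)=C\CO | intermediate (not isolated)
9 | (4E,8Z)-10-hydroxy-4,8-dimethyldeca-4,8-dienal | O=CCC/C(C)=C/CC/C(C)=C\CO | intermediate
10 | (2S,4E,8Z)-10-hydroxy-4,8-dimethyl-2-[(2,2,6,6-tetramethylpiperidin-1-yl)oxy]deca-4,8-dienal | O=C[C@@H](ON1C(C)(C)CCCC1(C)C)C/C(C)=C/CC/C(C)=C\CO | intermediate
11 | methyl propiolate | C#CC(=O)OC | starting material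
12 | methyl 2-(diisobutylalumanyl)prop-2-enoate | C=C(C(=O)OC)[Al](CC(C)C)CC(C)C | intermediate (not isolated)
13 | methyl (4S,6E,10Z)-3,12-dihydroxy-6,10-dimethyl-2-methylidene-4-[(2,2,6,6-tetramethylpiperidin-1-yl)oxy]dodeca-6,10-dienoate (C3 epimers) | COC(=O)C(=C)C(O)[C@@H](ON1C(C)(C)CCCC1(C)C)C/C(C)=C/CC/C(C)=C\CO | intermediate
14 | methyl (4S,6E,10Z)-3-hydroxy-6,10-dimethyl-2-methylidene-12-oxo-4-[(2,2,6,6-tetramethylpiperidin-1-yl)oxy]dodeca-6,10-dienoate (C3 epimers) | COC(=O)C(=C)C(O)[C@@H](ON1C(C)(C)CCCC1(C)C)C/C(C)=C/CC/C(C)=C\C=O | intermediate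
15 | methyl (2Z,4S,6E,10Z)-2-(bromomethyl)-6,10-dimethyl-12-oxo-4-[(2,2,6,6-tetramethylpiperidin-1-yl)oxy]dodeca-2,6,10-trienoate | COC(=O)/C(CBr)=C/[C@@H](ON1C(C)(C)CCCC1(C)C)C/C(C)=C/CC/C(C)=C\C=O | intermediate
16 | allylchromium dichloride derived from 15 (trivalent chromium on C13) | COC(=O)C(C[Cr](Cl)Cl)=C[C@@H](ON1C(C)(C)CCCC1(C)C)C/C(C)=C/CC/C(C)=C\C=O | intermediate (not isolated)
17 | chromium alkoxide of the ring-closed hydroxy ester (ten-membered carbocycle, lactone still open) | C=C(C(=O)OC)[C@H]1[C@H](O[Cr](Cl)Cl)/C=C(/C)CC/C=C(\C)C[C@@H]1ON2C(C)(C)CCCC2(C)C | intermediate (not isolated)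
18 | (3aS,4S,6E,10Z,11aR)-6,10-dimethyl-3-methylidene-4-[(2,2,6,6-tetramethylpiperidin-1-yl)oxy]-3a,4,5,8,9,11a-hexahydrocyclodeca[b]furan-2(3H)-one | C=C1C(=O)O[C@@H]2/C=C(/C)CC/C=C(\C)C[C@H](ON3C(C)(C)CCCC3(C)C)[C@@H]12 | intermediate
19 | angelic acid, (2Z)-2-methylbut-2-enoic acid | C/C=C(/C)C(O)=O | starting material
20 | (2Z)-2-methylbut-2-en-1-ol | C/C=C(/C)CO | intermediate
21 | [(2R,3S)-2,3-dimethyloxiran-2-yl]methanol | OC[C@@]1(C)O[C@H]1C | intermediate
22 | (2S,3S)-2,3-dimethyloxirane-2-carboxylic acid | OC(=O)[C@@]1(C)O[C@H]1C | intermediate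
23 | (3aR,4R,6E,10Z,11aR)-6,10-dimethyl-3-methylidene-2-oxo-2,3,3a,4,5,8,9,11a-octahydrocyclodeca[b]furan-4-yl (2S,3S)-2,3-dimethyloxirane-2-carboxylate | C=C1C(=O)O[C@@H]2/C=C(/C)CC/C=C(\C)C[C@@H](OC(=O)[C@@]3(C)O[C@H]3C)[C@@H]12 | intermediate
24 | (1R,6R,7R,8R,10R,4Z)-1,10-epoxy-8-{[(2S,3S)-2,3-dimethyloxiran-2-yl]carbonyloxy}germacra-4,11(13)-dien-12,6-olide | C=C1C(=O)O[C@@H]2/C=C(/C)CC[C@H]3O[C@]3(C)C[C@@H](OC(=O)[C@@]3(C)O[C@H]3C)[C@@H]12 | target

**Step count**
Total: 14 steps. Longest linear sequence: 11 steps (steps 1–9, 13 and 14, from geranyl bromide).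

**Three steps most likely to fail**

Step 13 (the proposed new method). The SN2 attack on the radical cation at the hindered C8 may be slow, elimination towards C7=C8 or C8=C9 may compete, and the alkenes may be oxidised. The fallback uses known chemistry and sets out from 18. Zinc dust in AcOH/THF/H2O at 50 °C reduces the N–O bond and gives the 8α-alcohol (3aR,4S,6E,10Z,11aR)-4-hydroxy-6,10-dimethyl-3-methylidene-3a,4,5,8,9,11a-hexahydrocyclodeca[b]furan-2(3H)-one F1. Mitsunobu esterification of this alcohol with 22 (PPh3, diisopropyl azodicarboxylate, toluene, 0 °C) inverts C8 and gives 23, where the route is rejoined.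

Step 9. The macrocyclisation may give oligomers, or the facial induction from C8 may be weak; the sense of this induction is the main stereochemical uncertainty of the route. The fallback changes the way the allyl nucleophile is made and sets out from 14. Acetylation (Ac2O, DMAP, pyridine, CH2Cl2) gives methyl (4S,6E,10Z)-3-acetoxy-6,10-dimethyl-2-methylidene-12-oxo-4-[(2,2,6,6-tetramethylpiperidin-1-yl)oxy]dodeca-6,10-dienoate F2. Pd(PPh3)4 (5 mol%, zerovalent palladium) and InI (1.5 equiv) in THF under slow addition convert the π-allylpalladium complex into an allylindium species (trivalent indium), which closes the same C6–C7 bond through a cyclic transition state and lactonises. The route is rejoined at 18; the ring fusion must be confirmed because allylindium additions can favour the syn adduct.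

Step 6. The hindered α-aminoxy aldehyde and the free hydroxyl may lead to incomplete addition or to reduction by residual iBu2AlH. The fallback sets out from 10 and uses the amine-catalysed Morita–Baylis–Hillman reaction with methyl acrylate (DABCO, neat or in MeOH, rt), which gives 13 directly; the route is rejoined at 13 and no new compound is formed.

Further compounds
F1 | step 13 | (3aR,4S,6E,10Z,11aR)-4-hydroxy-6,10-dimethyl-3-methylidene-3a,4,5,8,9,11a-hexahydrocyclodeca[b]furan-2(3H)-one | C=C1C(=O)O[C@@H]2/C=C(/C)CC/C=C(\C)C[C@H](O)[C@@H]12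
F2 | step 9 | methyl (4S,6E,10Z)-3-acetoxy-6,10-dimethyl-2-methylidene-12-oxo-4-[(2,2,6,6-tetramethylpiperidin-1-yl)oxy]dodeca-6,10-dienoate | COC(=O)C(=C)C(OC(C)=O)[C@@H](ON1C(C)(C)CCCC1(C)C)C/C(C)=C/CC/C(C)=C\C=O
F0 | step 6 | none | none
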